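Early in the delta run, D climbs at 0.00550 min⁻¹ of the J charged up to 8.00 min, and between 15.0 min and 40.0 min it climbs at 0.00440 min⁻¹, which is less, so the delta readings, with their scatter, show no rise in rate after the later portions of E.

| flask | J | E | temperature | remark | time |
|---|---|---|---|---|---|
| theta | 15 mM | 16 mM (in portions, 3) | 20 °C | run made earlier; portions every 8.0 min |  |
| delta | 16 mM | 16 mM (in portions, 3) | 31 °C | run made earlier; portions every 8.0 min |  |
| zeta | 21 mM | 16 mM (in portions, 3) | 20 °C | run made earlier; portions every 8.0 min |  |
| green | 12 mM | 16.0 mM | 25 °C | everything together at the start | 80 min |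
| red | 20 mM | 16.0 mM (in portions, 3) | 25 °C | the portions of E follow each other after 8.0 min, the first at the start | 80 min |

- theta (time / min: D / %): 10.0: 0; 20.0: 3.6; 30.0: 3.8; 40.0: 3.9
- delta (time / min: D / %): 3.00: 1.5; 8.00: 4.4; 15.0: 8.6; 40.0: 19.6
- zeta (time / min: D / %): 5.00: 2.8; 15.0: 2.6; 25.0: 4.1; 40.0: 6.4

(each reading ± 1 percentage point)

- the winner by amount of D, in percent of the J charged; "neither" if no more than 2 percentage points parts them (green / red / neither)
- how much D is there at the end, in percent of the J charged: green
- how much D is there at the end, in percent of the J charged: red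

- a reading or a percentage of D counts all its forms, free or not

The quick number rests on one quantity. At 20 °C, the theta and zeta runs stand at 3.9% and 6.4% after 40.0 min. That gap of 2.5 percentage points is set against a scatter of 1 point on each reading, so the two runs do not force the percent rate to depend on J.

The reckoning here therefore treats the fall of J as first order. Taking -ln(1-y)/t from the 40.0 min readings gives a mean of 0.00132 min⁻¹ at 20 °C, and delta gives 0.00545 min⁻¹ at 31 °C. With ln k taken as straight in temperature, 25 °C lies 0.455 of the way along, which gives 0.00252 min⁻¹: the first-order rate constant, the fraction of the J present that turns to D each minute. It is a reading and carries the scatter.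

Holding J at its charge for 80 min gives a first pass of 20.2%. But J falls meanwhile, so that answer goes back in: the mean J is 89.9% of the charge, and the second pass gives 18.1%. The J charged does not enter this reckoning, so it gives green and red the same figure and says neither.

The forecast differs. It names red, with 20% for red (14% to 26%) and 13% for green (9% to 18%), on the ground that “The percent rate therefore rises with J”.

Green ends at 19.7% and red at 19.3%, inside the margin of 2 points, so the outcome is neither.

    J ⇌ D + Z (K = 0.0700 M, k = 0.00290 min⁻¹, Ea = 87.0 kJ mol⁻¹, ΔH = −43.0 kJ mol⁻¹)
    J + D ⇌ L, settled at all times (K = 73.0 L mol⁻¹, ΔH = −6.00 kJ mol⁻¹)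
    J + Z ⇌ X, settled at all times (K = 130 L mol⁻¹, ΔH = −52.0 kJ mol⁻¹)
    E + Z → Q (k = 33.0 L mol⁻¹ min⁻¹, Ea = 53.0 kJ mol⁻¹)
    (constants at 25 °C)

Green stays within 5 points of its figure for J from 1.5 mM to 96 mM at least, with the other amounts and the time held. Put to the red flask left until 5.0 h, 0.00252 min⁻¹ gives a first pass of 75.6% and a second of 47.0%, and that flask holds, all forms of D counted, 50.1% of the J charged.

The earlier runs and the new flask are calculated with constants of no real substance; scatter was added.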